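## Retrosynthetic overview
1. Target 9 is a head-to-tail [2+2] cross-dimer. Cutting the cyclobutane bonds C1–C8 and C6–C7 gives styrylpyranone 4 (exocyclic E-alkene) and phenethylpyranone 7 (ring C5=C6 alkene).
2. The cyclobutane, and with it the 2-oxabicyclo[4.2.0]octenone, is the only ring formed. Both pyranone rings come from 1. All four stereocentres are set in one enantioselective photocycloaddition inside a chiral Brønsted-acid ion pair.
3. 4 comes from 1 and benzaldehyde by vinylogous aldol condensation. 7 comes from 1 and benzyl bromide by vinylogous enolate alkylation.

Assumption: the sense of induction of the new step cannot be predicted, so the catalyst, equally accessible in both forms, is used as the enantiomer that delivers the drawn configuration; the catalyst (known class, made separately) is not counted as a step.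

Catalyst used in step 3: IDPi is an imidodiphosphorimidate built from two 3,3'-bis[3,5-bis(trifluoromethyl)phenyl]-BINOL units of the same configuration. Both phosphorus atoms carry P=N–SO2CF3, and the acidic N–H bridges them.

## Route

Step 1
Reactants: 1 4-methoxy-6-methyl-2H-pyran-2-one; 2 benzaldehyde
Product: 4 5,6-dehydrokavain [4-methoxy-6-((E)-2-phenylethenyl)-2H-pyran-2-one], via aldol adduct 3 (not isolated)
Conditions: Mg(OMe)2 (2 equiv), MeOH, reflux, 16 h; then 1 M HCl
Reagents that add atoms: benzaldehyde (compound 2), O=Cc1ccccc1
Why: Vinylogous aldol condensation: the C6-methyl group is deprotonated as a magnesium-chelated dienolate, adds to the aldehyde, and the transient racemic carbinol 3 loses water by E1cB in the same flask to give only the conjugated E-alkene, so no stereocentre remains.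

Step 2
Reactants: 1 4-methoxy-6-methyl-2H-pyran-2-one; 5 benzyl bromide
Product: 7 4-methoxy-6-(2-phenylethyl)-2H-pyran-2-one (7,8-dihydro-5,6-dehydrokavain), via lithium dienolate 6 (not isolated)
Conditions: LDA (1.1 equiv, commercial solution), THF/DMPU, −78 °C, 45 min; then BnBr (1.2 equiv), −78 to −20 °C; aq. NH4Cl
Reagents that add atoms: benzyl bromide (compound 5), BrCc1ccccc1
Why: Vinylogous enolate alkylation (SN2): the extended dienolate 6 reacts at its exocyclic carbon with the reactive benzylic bromide, and no stereocentre is formed.

Step 3
Reactants: 4 5,6-dehydrokavain; 7 4-methoxy-6-(2-phenylethyl)-2H-pyran-2-one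
Product: 9 (1R,6S,7S,8S)-5-methoxy-8-(4-methoxy-2-oxo-2H-pyran-6-yl)-7-phenyl-1-(2-phenylethyl)-2-oxabicyclo[4.2.0]oct-4-en-3-one, via hydroxypyrylium ion pair 8 (not isolated)
Conditions: 4 (1 equiv, syringe pump over 10 h, final 0.02 M), 7 (5 equiv, excess recovered), IDPi (10 mol %, whichever enantiomer leads to 9), dry CH2Cl2, Ar, −60 °C, hν 440 nm LED (>420 nm filter), 24 h; direct chromatography
Reagents that add atoms: none
Why: Proposed new method: the confined, strongly acidic chiral IDPi protonates the vinylogous-carbonate carbonyl of 4 (the most basic species present, because the cation delocalises into the styryl arm) to give contact ion pair 8, whose styrylpyrylium absorption should lie 50–80 nm to the red, so 440 nm light excites only catalyst-bound 4 (free 4 ends near 400 nm, 7 and 9 near 320 nm), which removes the racemic background and product cycloreversion; the excited cation is anchored by its O–H···anion hydrogen bond with one π-face walled off by the 3,3'-aryl groups and its pyrylium end buried in the pocket, so neutral 7 can only stack antiparallel on the open face under the protruding phenyl/alkene part, where the nucleophilic enol-ether carbon C5 of 7 bonds to the electrophilic benzylic terminus and C6 bonds to the carbon next to the pyrylium; this gives the head-to-tail regiochemistry, the cis ring fusion (ring alkene), the trans phenyl/pyranonyl pair (E-alkene, also the favoured result of stepwise closure) and phenyl cis to the lactone ring, while the chiral anion fixes the absolute configuration of all four centres at once, and proton transfer from the less basic product to fresh 4 turns the acid over; closest known reaction types are chromophore-activated enantioselective [2+2] photocycloaddition of enones and coumarins with chiral Lewis acids, chiral phosphate/iminium ion-pair [2+2] photocycloaddition, IDPi counteranion-directed photochemical cycloadditions of cationic olefin species, and the [2+2] photodimerisation of styrylpyrylium salts and styrylpyranones, none of which has been shown for a protonated 2-pyranone or with a 2-pyranone C5=C6 bond as partner in a catalytic enantioselective crossed reaction.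

In 9 the ring fusion is cis. The phenethyl group (C1), H-6, H-7 and the pyranonyl group (C8) lie on one face of the cyclobutane. The lactone O2, C5, the phenyl group (C7) and H-8 lie on the other face.

## Compound list
1 | 4-methoxy-6-methyl-2H-pyran-2-one | COc1cc(C)oc(=O)c1 | starting material
2 | benzaldehyde | O=Cc1ccccc1 | starting material
3 | 6-(2-hydroxy-2-phenylethyl)-4-methoxy-2H-pyran-2-one (racemic aldol adduct, present as Mg alkoxide, dehydrated in the same flask) | COc1cc(CC(O)c2ccccc2)oc(=O)c1 | intermediate
4 | 5,6-dehydrokavain, 4-methoxy-6-[(E)-2-phenylethenyl]-2H-pyran-2-one | COc1cc(/C=C/c2ccccc2)oc(=O)c1 | intermediate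
5 | benzyl bromide | BrCc1ccccc1 | starting material
6 | lithium 4-methoxy-6-methylidene-6H-pyran-2-olate (extended dienolate of 1) | C=C1C=C(OC)C=C([O-])O1.[Li+] | intermediate
7 | 4-methoxy-6-(2-phenylethyl)-2H-pyran-2-one | COc1cc(CCc2ccccc2)oc(=O)c1 | intermediate
8 | 2-hydroxy-4-methoxy-6-[(E)-2-phenylethenyl]pyrylium (counter-ion: the chiral IDPi anion of the catalyst) | COc1cc(O)[o+]c(/C=C/c2ccccc2)c1 | intermediate
9 | (1R,6S,7S,8S)-5-methoxy-8-(4-methoxy-2-oxo-2H-pyran-6-yl)-7-phenyl-1-(2-phenylethyl)-2-oxabicyclo[4.2.0]oct-4-en-3-one (CNP0185330.1) | COC1=CC(=O)O[C@]2(CCc3ccccc3)[C@H]1[C@H](c1ccccc1)[C@H]2c1cc(OC)cc(=O)o1 | target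

## Step count and risks
Total step count: 3. Longest linear sequence: 2 (1 → 4 → 9 or 1 → 7 → 9).

**Step 3 (proposed new step, highest risk).**
- The excited ion pair may decay only by E/Z isomerisation.
- 4 may homodimerise.
- A pyrylium-over-pyranone stack may give the other diastereomer.
- The ee may be low.

Fallback with known chemistry, setting out from 4 and 7: run a racemic crossed [2+2] photocycloaddition. Use thioxanthone (10 mol %) at 405 nm, or direct 365 nm irradiation, on a concentrated degassed CH2Cl2 solution of 4 with 7 in excess. Isolate the head-to-tail, phenyl-cis-to-lactone diastereomer by chromatography as a 1:1 mixture of 9 and the mirror image of the target F3. Separate the two enantiomers by preparative HPLC on an amylose tris(3,5-dimethylphenylcarbamate) phase, and assign them by ECD. The route is rejoined at 9.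

**Step 2.**
- Lithiation at C3 may compete.
- Double benzylation may occur.
- The pyranone ring may open.

Fallback, setting out from 4: hydrogenate the exocyclic alkene chemoselectively (H2 1 atm, 5 % Pd/C, EtOAc, rt, stopped after 1 equiv uptake). This gives 7 directly and rejoins the route at 7. It makes no new compound (entry F0). The longest linear sequence then becomes 3.

**Step 1.**
- Methoxide may open the pyranone ring.
- Conversion may be low.

Fallback, setting out from 1:
1. Wohl–Ziegler bromination (NBS, AIBN, PhCF3, reflux) gives 6-(bromomethyl)-4-methoxy-2H-pyran-2-one F1.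
2. Michaelis–Arbuzov reaction with P(OEt)3 at 120 °C gives diethyl [(4-methoxy-2-oxo-2H-pyran-6-yl)methyl]phosphonate F2.
3. Horner–Wadsworth–Emmons olefination of 2 (NaH, THF, 0 °C) gives the E-alkene and rejoins the route at 4.

## Further compounds
F1 | step 1 | 6-(bromomethyl)-4-methoxy-2H-pyran-2-one | COc1cc(CBr)oc(=O)c1
F2 | step 1 | diethyl [(4-methoxy-2-oxo-2H-pyran-6-yl)methyl]phosphonate | CCOP(=O)(Cc1cc(OC)cc(=O)o1)OCC
F0 | step 2 | none | none
F3 | step 3 | (1S,6R,7R,8R)-5-methoxy-8-(4-methoxy-2-oxo-2H-pyran-6-yl)-7-phenyl-1-(2-phenylethyl)-2-oxabicyclo[4.2.0]oct-4-en-3-one (mirror image of 9) | COC1=CC(=O)O[C@@]2(CCc3ccccc3)[C@@H]1[C@@H](c1ccccc1)[C@@H]2c1cc(OC)cc(=O)o1
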